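**Retrosynthetic overview**
1. Target ⇒ its 4-O-benzyl ether, with hydrogenolysis last. C3 is an acidic β-keto-lactone carbon, so its trans (S) configuration follows from C4 by equilibration.
2. C3–aroyl bond ⇒ lithium enolate of (R)-4-(3,4-dimethoxybenzyl)butyrolactone + 4-(benzyloxy)-3-methoxybenzoyl chloride.
3. Key disconnection, ring O1–C5 bond ⇒ prochiral 3-(3,4-dimethoxybenzyl)cyclobutanone. A catalytic enantioselective oxygen insertion builds the lactone and sets C4 (R), the only non-epimerisable stereocentre.
4. Cyclobutanone ⇒ methyl eugenol + the keteniminium salt of N,N-dimethylacetamide ([2+2]).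
5. Ring order: both arenes are bought. The cyclobutane is made first and is then expanded to the butyrolactone.

The sense of induction of the new catalyst cannot be predicted, so a test run assigns which of its equally accessible enantiomers leads to the R lactone. The sense of induction is also uncertain in the fallback, where the (S,S) lithium amide is assumed to give the R lactone; if a test run gives the S lactone, the equally accessible (R,R) amide is used.

Catalyst of step 2: IDP acid, the imidodiphosphoric acid HN[P(=O)(O2C44H44)]2 (C88H89NO6P2). It is built from two homochiral 3,3'-bis(2,4,6-triethylphenyl)-1,1'-bi-2-naphthol units.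

**Step 1**
Reactants: 1 methyl eugenol (4-allyl-1,2-dimethoxybenzene); 2 N,N-dimethylacetamide (1.2 equiv)
Product: 5 3-(3,4-dimethoxybenzyl)cyclobutan-1-one, via keteniminium triflate 3 (not isolated), via cyclobutaniminium triflate 4 (not isolated)
Conditions: Tf2O (1.2 equiv), 2,4,6-collidine (1.2 equiv), ClCH2CH2Cl, 0 to 80 °C, 16 h; then H2O, 80 °C, 2 h
Reagents that add atoms: water, O
Why: Ghosez keteniminium–alkene [2+2] cycloaddition, in which the terminal alkene carbon attacks the central carbon of 3 so that the benzyl-bearing carbon becomes C3, and hydrolysis of iminium salt 4 gives the achiral, prochiral ketone 5 (no stereocentre yet).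

**Step 2**
Reactants: 5 3-(3,4-dimethoxybenzyl)cyclobutan-1-one
Product: 7 (R)-4-(3,4-dimethoxybenzyl)dihydrofuran-2(3H)-one, via Criegee adduct 6 (not isolated)
Conditions: IDP acid C88H89NO6P2 (5 mol %, the enantiomer that gives (R)-7), 35 % aq. H2O2 (1.5 equiv), CHCl3, −40 °C, 48 h
Reagents that add atoms: hydrogen peroxide, OO
Why: Proposed new method: a confined chiral imidodiphosphoric acid is used for the first time for a desymmetrising Baeyer–Villiger oxygen insertion; its P–OH/P=O pair first delivers H2O2 to the strained ketone to give the achiral adduct 6 and then holds 6 at two points (P=O takes the carbinol proton, P–OH protonates the distal peroxide oxygen so that water leaves), and because the narrow C2-symmetric pocket lets the veratrylmethyl arm leave through only one channel, only one O–O rotamer fits, so only one of the two enantiotopic ring CH2 groups stands antiperiplanar to the O–O bond and migrates, which forms the O1–C5 bond and fixes C4 as R, while release of cyclobutanone strain lets the reaction run at −40 °C where the uncatalysed background is negligible; the closest known reaction types are the BINOL-phosphoric-acid-catalysed Baeyer–Villiger oxidation of 3-substituted cyclobutanones with aqueous H2O2 (less selective for flexible 3-benzyl groups than for 3-aryl groups) and the imidodiphosphoric-acid-catalysed sulfoxidation with aqueous H2O2.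

**Step 3**
Reactants: 7 (R)-4-(3,4-dimethoxybenzyl)dihydrofuran-2(3H)-one; 8 4-(benzyloxy)-3-methoxybenzoic acid (1.1 equiv)
Product: 12 (3S,4R)-3-[4-(benzyloxy)-3-methoxybenzoyl]-4-(3,4-dimethoxybenzyl)dihydrofuran-2(3H)-one, via acid chloride 9 (not isolated), via lactone lithium enolate 10 (not isolated), via ketolactone lithium enolate 11 (not isolated)
Conditions: 8, (COCl)2, cat. DMF, CH2Cl2, rt, concentrate; 7, LiN(SiMe3)2 (2.2 equiv), THF, −78 °C, then 9 in THF, −78 to −20 °C; 1 M HCl
Reagents that add atoms: none
Why: Crossed Claisen-type C-acylation of a lactone lithium enolate by an aroyl chloride, in which the second equivalent of base stores the product as chelated enolate 11 and its protonation and equilibration place the aroyl group trans to the C4 benzyl group, so C3 (S) is set under thermodynamic control while C4 is not touched.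

**Step 4**
Reactants: 12 (3S,4R)-3-[4-(benzyloxy)-3-methoxybenzoyl]-4-(3,4-dimethoxybenzyl)dihydrofuran-2(3H)-one
Product: 13 (3S,4R)-4-(3,4-dimethoxybenzyl)-3-(4-hydroxy-3-methoxybenzoyl)dihydrofuran-2(3H)-one (target)
Conditions: H2 (1 atm), Pd/C (10 wt % Pd, 5 mol %), EtOAc, rt, 2–4 h
Reagents that add atoms: none
Why: Catalytic hydrogenolysis of the benzyl aryl ether on zerovalent palladium is much faster in a neutral solvent than reduction of the electron-rich aryl ketone, C4 is inert and C3 stays in its thermodynamically preferred trans arrangement.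

**Compound list**
1 | methyl eugenol (4-allyl-1,2-dimethoxybenzene) | C=CCc1ccc(OC)c(OC)c1 | starting material
2 | N,N-dimethylacetamide | CC(=O)N(C)C | starting material
3 | N,N-dimethylketeniminium triflate | C=C=[N+](C)C.[O-]S(=O)(=O)C(F)(F)F | intermediate
4 | N-[3-(3,4-dimethoxybenzyl)cyclobutylidene]-N-methylmethanaminium triflate | C[N+](C)=C1CC(Cc2ccc(OC)c(OC)c2)C1.[O-]S(=O)(=O)C(F)(F)F | intermediate
5 | 3-(3,4-dimethoxybenzyl)cyclobutan-1-one (achiral) | O=C1CC(Cc2ccc(OC)c(OC)c2)C1 | intermediate
6 | 1-hydroperoxy-3-(3,4-dimethoxybenzyl)cyclobutan-1-ol (Criegee adduct; achiral, C1 epimers not distinguished) | OOC1(O)CC(Cc2ccc(OC)c(OC)c2)C1 | intermediate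
7 | (R)-4-(3,4-dimethoxybenzyl)dihydrofuran-2(3H)-one | O=C1C[C@@H](Cc2ccc(OC)c(OC)c2)CO1 | intermediate
8 | 4-(benzyloxy)-3-methoxybenzoic acid | COc1cc(C(O)=O)ccc1OCc1ccccc1 | starting material
9 | 4-(benzyloxy)-3-methoxybenzoyl chloride | COc1cc(C(Cl)=O)ccc1OCc1ccccc1 | intermediate
10 | lithium (R)-4-(3,4-dimethoxybenzyl)-4,5-dihydrofuran-2-olate | [Li+].[O-]C1=C[C@@H](Cc2ccc(OC)c(OC)c2)CO1 | intermediate
11 | lithium (Z)-[4-(benzyloxy)-3-methoxyphenyl][(4R)-4-(3,4-dimethoxybenzyl)-2-oxodihydrofuran-3(2H)-ylidene]methanolate | [Li+].[O-]/C(c1ccc(OCc2ccccc2)c(OC)c1)=C1\C(=O)OC[C@@H]1Cc1ccc(OC)c(OC)c1 | intermediate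
12 | (3S,4R)-3-[4-(benzyloxy)-3-methoxybenzoyl]-4-(3,4-dimethoxybenzyl)dihydrofuran-2(3H)-one (trans) | COc1cc(C(=O)[C@H]2C(=O)OC[C@@H]2Cc2ccc(OC)c(OC)c2)ccc1OCc1ccccc1 | intermediate
13 | (3S,4R)-4-(3,4-dimethoxybenzyl)-3-(4-hydroxy-3-methoxybenzoyl)dihydrofuran-2(3H)-one (trans) | COc1cc(C(=O)[C@H]2C(=O)OC[C@@H]2Cc2ccc(OC)c(OC)c2)ccc1O | target

**Step count:** 4 steps in total; acid chloride 9 is made and consumed within step 3. Longest linear sequence: 4 (1 → 5 → 7 → 12 → 13).

**Steps most likely to fail**

**Step 2 (the proposed new method).**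
- Risk: the pocket may be too tight for turnover, or the ee may be too low.
- Fallback: it uses known chemistry, sets out from 5 and comes back at 7.
- Desymmetrising deprotonation of 5 with the chiral base LiN[(S)-CHMePh]2 in the presence of Et3SiCl (THF, −100 °C) gives (R)-{[3-(3,4-dimethoxybenzyl)cyclobut-1-en-1-yl]oxy}triethylsilane F1.
- Ozonolysis of its electron-rich C=C bond (O3, CH2Cl2–MeOH, −78 °C, stopped at one equivalent) and NaBH4 reduction in the same flask give (R)-4-(3,4-dimethoxyphenyl)-3-(hydroxymethyl)butanoic acid F2. This acid closes to 7 on acidification with 1 M HCl.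
- The stereocentre is then set by selective C–H removal instead of oxygen insertion. A modest ee can be raised by recrystallising 12.

**Step 1.**
- Risk: the keteniminium ion, or its O-triflyl precursor, may acylate the electron-rich veratryl ring instead of adding to the alkene.
- Fallback: it sets out from 1 and comes back at 5.
- Neutral dichloroketene F3, generated from Cl3CCOCl and Zn(Cu) couple in Et2O, adds to 1 to give rac-2,2-dichloro-3-(3,4-dimethoxybenzyl)cyclobutan-1-one F4.
- Zn dust in AcOH (rt to 70 °C) then removes both chlorines to give 5.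
- This costs one more step, but the ketene does not attack arenes.

**Step 3.**
- Risk: O-acylation or double acylation of the enolates, or consumption of 9 by the amide base.
- Fallback: it sets out from 7 and comes back at 12.
- Aldol addition of enolate 10 to commercial 4-(benzyloxy)-3-methoxybenzaldehyde (THF, −78 °C) occurs anti to the C4 benzyl group. It gives (3S,4R)-3-{[4-(benzyloxy)-3-methoxyphenyl](hydroxy)methyl}-4-(3,4-dimethoxybenzyl)dihydrofuran-2(3H)-one F5 as a mixture of carbinol epimers.
- Dess–Martin periodinane (CH2Cl2, rt) oxidises both epimers to the single ketone 12.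

**Further compounds**
F1 | step 2 | (R)-{[3-(3,4-dimethoxybenzyl)cyclobut-1-en-1-yl]oxy}triethylsilane | CC[Si](CC)(CC)OC1=C[C@H](Cc2ccc(OC)c(OC)c2)C1
F2 | step 2 | (R)-4-(3,4-dimethoxyphenyl)-3-(hydroxymethyl)butanoic acid | OC[C@@H](CC(=O)O)Cc1ccc(OC)c(OC)c1
F3 | step 1 | dichloroketene | ClC(Cl)=C=O
F4 | step 1 | rac-2,2-dichloro-3-(3,4-dimethoxybenzyl)cyclobutan-1-one | O=C1CC(Cc2ccc(OC)c(OC)c2)C1(Cl)Cl
F5 | step 3 | (3S,4R)-3-{[4-(benzyloxy)-3-methoxyphenyl](hydroxy)methyl}-4-(3,4-dimethoxybenzyl)dihydrofuran-2(3H)-one (carbinol epimers) | COc1cc(C(O)[C@H]2C(=O)OC[C@@H]2Cc2ccc(OC)c(OC)c2)ccc1OCc1ccccc1
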